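Your delta run holds level near 89.3% of target from 12.0 min on, while theta, with more second substrate, reads 69% at 12.0 min.

the same everywhere: starting material 0.25 M; gas 110 mM (held)

| flask | second substrate | remark | time |
|---|---|---|---|
| delta | 0.12 M | run made earlier |  |
| theta | 0.50 M | run made earlier |  |
| flask | 0.250 M |  | 25 min |

- delta (time / min: target / %): 2.00: 45; 6.00: 83; 12.0: 89; 20.0: 90; 25.0: 89
- theta (time / min: target / %): 2.00: 36; 4.00: 56; 8.00: 68; 12.0: 69; 25.0: 62

(standard deviation of a reading: 2 percentage points)

- at the start none of the gas is in solution
- reagent is what gas becomes in solution

- how much target there is at 25 min, in percent of the starting material charged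
- concentration of reagent in solution at 25 min, in percent of saturation

Take an even split as the zero of your scale. Delta makes 0.223 M of target from 0.12 M of second substrate, so target does not carry second substrate one to one. Suppose, then, that starting material has two exits, one to target and one whose rate goes with second substrate. At some amount of second substrate the exits take equal shares, and target's share is that amount over itself plus the second substrate charged.

Delta puts this even-split amount, a selectivity factor in concentration, at 1.01 M. Carried to theta, it gives 66.8%, and for your flask 80.1%.

The weak link is theta's fall from 69% to 62%, which could mean that target decays. Delta reads 89% and then 89% over the same span, but delta holds less second substrate, and theta's fall of 7 percentage points stands against a scatter of 2 points on each reading, so these two runs leave decay open. You choose to set decay aside and average theta's last readings to 66.3%. That gives an even-split amount of 0.985 M from a separate run, and on that choice you commit to your figure for the flask.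

The forecast says 77% of target, below your figure, and 98% for reagent. Its ground for reagent: “demand is tiny, so reagent is essentially saturated”.

The flask gives 80.8% of target, with reagent at 80.4% of saturation.

    starting material + second substrate → cross product (k = 0.00617 M⁻¹ s⁻¹)
    starting material + reagent → target (k = 0.0738 M⁻¹ s⁻¹)
    2 reagent → homo dimer (k = 0.0769 M⁻¹ s⁻¹)
    second substrate + reagent → second product (k = 0.00731 M⁻¹ s⁻¹)
    gas ⇌ reagent, rate k5*(csat - [reagent]) (kL = 0.0583 s⁻¹)

In the flask at 11.1 min, reagent goes to homo dimer 85 times as fast as to target. At that moment it is made 1.00 times as fast as it is used. The even-split amount gave 80.1% for this flask. For a neighbour flask charged with 1.0 M of second substrate it gives 50.2%, and that neighbour holds 47.6% of target.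

The numbers in the tables are simulated from invented constants, noise included.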